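**Retrosynthetic overview**

- Locants: C1 is the quaternary oxirane carbon bearing C7H2OBz, C2 is CHOAc, C3 is CHOBz, C4=C5 is the alkene, C6 is the oxirane CH. The strategy rests on the vinyl oxirane C4=C5–C6(–O–)C1: it is the ring diene C1=C6–C5=C4 plus one oxygen, and arises by contracting a C1,C4-peroxide bridge (a 2,3-dioxabicyclo[2.2.2]oct-5-ene) onto C6.
- Disconnections, backwards: C3–OBz (Mitsunobu inversion of the cis C3 alcohol) ⇒ C3 silyl ether of the vinyl oxirane ⇒ (PPh3, loss of the C4 oxygen with SN2′ closure) endoperoxide ⇒ (singlet oxygen [4+2]) cis-2,3-dioxygenated cyclohexa-1,3-diene.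
- The diene comes from the microbial (1S,2S)-bromodiol, which supplies C2 and the cis oxygen pair that steers the oxygenation: distal silylation, Stille hydroxymethylation (C7), primary benzoylation, C2 acetylation. The esters are installed after the palladium step so that no allylic carboxylate meets Pd(0).
- Ring order: the carbocycle is in the starting material; the 1,2-dioxine ring is closed in step 5; the oxirane is closed in step 6 as the peroxide ring opens.

Key step: step 5

Remark: C1–C7 in the text are the target locants defined above; β is the ring face of the C2 oxygen and α the opposite face; systematic names carry their own numbering. The bromodiol 1 is taken as the commercial dioxygenase product of bromobenzene.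

**Route**

Step 1
Reactants: 1 (1S,2S)-3-bromocyclohexa-3,5-diene-1,2-diol
Product: 2 (1S,6S)-2-bromo-6-[(tert-butyldimethylsilyl)oxy]cyclohexa-2,4-dien-1-ol
Conditions: TBSCl (1.05 equiv), imidazole, DMF, −20 → 0 °C
Reagents that add atoms: tert-butyldimethylsilyl chloride, CC(C)(C)[Si](C)(C)Cl
Why: Regioselective O-silylation (chlorosilane/imidazole protocol) should take the hydroxyl remote from bromine first, because the one next to the C–Br carbon is more hindered and inductively less nucleophilic; no stereocentre is touched.

Step 2
Reactants: 2 (1S,6S)-2-bromo-6-[(tert-butyldimethylsilyl)oxy]cyclohexa-2,4-dien-1-ol; 3 (tributylstannyl)methanol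
Product: 4 (1R,6S)-6-[(tert-butyldimethylsilyl)oxy]-2-(hydroxymethyl)cyclohexa-2,4-dien-1-ol
Conditions: Pd(PPh3)4 (10 mol %), degassed 1,4-dioxane, 80 °C, dark
Reagents that add atoms: none
Why: Migita–Kosugi–Stille cross-coupling (oxidative addition of Pd(0) into the alkenyl C–Br bond, transfer of the oxygen-bearing CH2OH group from tin in preference to butyl, reductive elimination) should replace Br by C7 with both ring stereocentres untouched, and running it while the ring carries no carboxylate ester avoids Pd(0) ionisation of an allylic ester and the aromatisation that would follow.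

Step 3
Reactants: 4 (1R,6S)-6-[(tert-butyldimethylsilyl)oxy]-2-(hydroxymethyl)cyclohexa-2,4-dien-1-ol
Product: 5 [(5S,6R)-5-[(tert-butyldimethylsilyl)oxy]-6-hydroxycyclohexa-1,3-dien-1-yl]methyl benzoate
Conditions: BzCl (1.05 equiv), pyridine, CH2Cl2, −40 → −20 °C
Reagents that add atoms: benzoyl chloride, O=C(Cl)c1ccccc1
Why: Chemoselective acylation (acid chloride/pyridine esterification) with one equivalent at low temperature should pick the unhindered primary allylic hydroxyl over the secondary one, which is flanked by the silyl ether and the ring substituent.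

Step 4
Reactants: 5 [(5S,6R)-5-[(tert-butyldimethylsilyl)oxy]-6-hydroxycyclohexa-1,3-dien-1-yl]methyl benzoate
Product: 6 [(5S,6R)-6-acetoxy-5-[(tert-butyldimethylsilyl)oxy]cyclohexa-1,3-dien-1-yl]methyl benzoate
Conditions: Ac2O, pyridine, DMAP (cat.), CH2Cl2, 0 °C
Reagents that add atoms: acetic anhydride, CC(=O)OC(C)=O
Why: DMAP-catalysed acetylation (nucleophilic acyl-transfer catalysis) should esterify the remaining secondary hydroxyl with retention at C2, giving the diene with its two ring oxygens cis and differentiated.

Step 5
Reactants: 6 [(5S,6R)-6-acetoxy-5-[(tert-butyldimethylsilyl)oxy]cyclohexa-1,3-dien-1-yl]methyl benzoate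
Product: 7 [(1R,4R,7S,8R)-7-acetoxy-8-[(tert-butyldimethylsilyl)oxy]-2,3-dioxabicyclo[2.2.2]oct-5-en-1-yl]methyl benzoate (peroxide bridge on the α face, anti to OAc and OTBS)
Conditions: O2, tetraphenylporphyrin (cat.), hν (visible), CH2Cl2, −30 °C
Reagents that add atoms: dioxygen (as singlet oxygen), O=O
Why: Sensitised singlet oxygen adds suprafacially across the ring-locked s-cis diene C1=C6–C5=C4 in a concerted [4+2] cycloaddition, forming the C1–O and C4–O bonds and leaving C5=C6; this is the photooxygenation of a cyclohexa-1,3-diene to a 2,3-dioxabicyclo[2.2.2]oct-5-ene, a reaction type established for protected arene cis-dihydrodiols. The 1,2-dioxine ring C1–O–O–C4–C5=C6 is closed by the cycloaddition itself, both C–O bonds forming in the one pericyclic event, which creates the bicyclo[2.2.2] skeleton. C1 and C4 become stereocentres together: their relative configuration follows from the suprafacial addition, and their absolute sense from the face of attack, which the two β oxygen substituents at C2 and C3 (acetate and bulky silyl ether) should direct to the open α face that carries only hydrogen. The step needs face selectivity and [4+2] over ene periselectivity; the first rests on both allylic substituents lying on one face, the second on the enforced s-cis geometry and on the allylic C–H bonds at C2, C3 and C7 being deactivated by their geminal oxygen substituents. The low temperature is chosen to keep the peroxide from rearranging to a bis-epoxide.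

Step 6
Reactants: 7 [(1R,4R,7S,8R)-7-acetoxy-8-[(tert-butyldimethylsilyl)oxy]-2,3-dioxabicyclo[2.2.2]oct-5-en-1-yl]methyl benzoate
Product: 8 [(1S,2S,3S,6S)-2-acetoxy-3-[(tert-butyldimethylsilyl)oxy]-7-oxabicyclo[4.1.0]hept-4-en-1-yl]methyl benzoate (oxirane α)
Conditions: PPh3 (1.05 equiv), dry CH2Cl2, 0 °C → rt
Reagents that add atoms: none
Why: Phosphine deoxygenation of an unsaturated bicyclic endoperoxide: PPh3 should attack the less hindered peroxide oxygen, the one on the secondary C4, and the C1 alkoxide so released closes onto C6 in a syn SN2′ displacement that expels Ph3P=O and moves the alkene to C4=C5, so the C1–O bond and configuration are kept and C6 receives the oxygen on the same α face by intramolecular delivery.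

Step 7
Reactants: 8 [(1S,2S,3S,6S)-2-acetoxy-3-[(tert-butyldimethylsilyl)oxy]-7-oxabicyclo[4.1.0]hept-4-en-1-yl]methyl benzoate
Product: 9 [(1S,2S,3S,6S)-2-acetoxy-3-hydroxy-7-oxabicyclo[4.1.0]hept-4-en-1-yl]methyl benzoate
Conditions: TBAF, AcOH (1:1), THF, 0 °C → rt
Reagents that add atoms: none
Why: Fluoride-mediated desilylation (Si–F bond formation drives Si–O cleavage) is buffered with acetic acid so that the freed C3 hydroxyl is never an alkoxide that could take over the cis-vicinal acetyl group or open the vinyl oxirane; no stereocentre changes.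

Step 8
Reactants: 9 [(1S,2S,3S,6S)-2-acetoxy-3-hydroxy-7-oxabicyclo[4.1.0]hept-4-en-1-yl]methyl benzoate; 10 benzoic acid
Product: 11 [(1S,2S,3R,6S)-2-acetoxy-3-(benzoyloxy)-7-oxabicyclo[4.1.0]hept-4-en-1-yl]methyl benzoate (target)
Conditions: PPh3, DIAD, THF, 0 °C → rt
Reagents that add atoms: none
Why: Mitsunobu reaction: the C3 hydroxyl is activated as its alkoxyphosphonium ion and displaced by benzoate in an SN2 step from the α face, which inverts C3 and turns the cis C2/C3 pair into the trans diester, while the C2 acetate, being syn to the leaving group, cannot participate.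

**Compound list**

1 | (1S,2S)-3-bromocyclohexa-3,5-diene-1,2-diol | O[C@H]1[C@@H](O)C=CC=C1Br | starting material
2 | (1S,6S)-2-bromo-6-[(tert-butyldimethylsilyl)oxy]cyclohexa-2,4-dien-1-ol | O[C@H]1[C@@H](O[Si](C)(C)C(C)(C)C)C=CC=C1Br | intermediate
3 | (tributylstannyl)methanol | CCCC[Sn](CCCC)(CCCC)CO | starting material
4 | (1R,6S)-6-[(tert-butyldimethylsilyl)oxy]-2-(hydroxymethyl)cyclohexa-2,4-dien-1-ol | O[C@H]1[C@@H](O[Si](C)(C)C(C)(C)C)C=CC=C1CO | intermediate
5 | [(5S,6R)-5-[(tert-butyldimethylsilyl)oxy]-6-hydroxycyclohexa-1,3-dien-1-yl]methyl benzoate | O[C@H]1[C@@H](O[Si](C)(C)C(C)(C)C)C=CC=C1COC(=O)c1ccccc1 | intermediate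
6 | [(5S,6R)-6-acetoxy-5-[(tert-butyldimethylsilyl)oxy]cyclohexa-1,3-dien-1-yl]methyl benzoate | CC(=O)O[C@H]1[C@@H](O[Si](C)(C)C(C)(C)C)C=CC=C1COC(=O)c1ccccc1 | intermediate
7 | [(1R,4R,7S,8R)-7-acetoxy-8-[(tert-butyldimethylsilyl)oxy]-2,3-dioxabicyclo[2.2.2]oct-5-en-1-yl]methyl benzoate | CC(=O)O[C@H]1[C@@H](O[Si](C)(C)C(C)(C)C)[C@H]2C=C[C@]1(COC(=O)c1ccccc1)OO2 | intermediate
8 | [(1S,2S,3S,6S)-2-acetoxy-3-[(tert-butyldimethylsilyl)oxy]-7-oxabicyclo[4.1.0]hept-4-en-1-yl]methyl benzoate | CC(=O)O[C@H]1[C@@H](O[Si](C)(C)C(C)(C)C)C=C[C@@H]2O[C@@]21COC(=O)c1ccccc1 | intermediate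
9 | [(1S,2S,3S,6S)-2-acetoxy-3-hydroxy-7-oxabicyclo[4.1.0]hept-4-en-1-yl]methyl benzoate | CC(=O)O[C@H]1[C@@H](O)C=C[C@@H]2O[C@@]21COC(=O)c1ccccc1 | intermediate
10 | benzoic acid | OC(=O)c1ccccc1 | starting material
11 | [(1S,2S,3R,6S)-2-acetoxy-3-(benzoyloxy)-7-oxabicyclo[4.1.0]hept-4-en-1-yl]methyl benzoate | CC(=O)O[C@H]1[C@H](OC(=O)c2ccccc2)C=C[C@@H]2O[C@@]21COC(=O)c1ccccc1 | target

**Totals**

Total step count: 8. Longest linear sequence: 8 steps (1 → 11).

**Steps most likely to fail**

Step 2 (Stille hydroxymethylation). The sp3 hydroxymethyl group transfers slowly from tin, so the coupling needs heat. At that temperature the cyclohexadienol may aromatise by loss of water or silanol, and butyl transfer or protodebromination may compete. The fallback brings in C7 as carbon monoxide and sets out from 2. Palladium-catalysed methoxycarbonylation (CO 1 atm, MeOH, Pd(OAc)2, dppp, Et3N, DMF, 60 °C) should give methyl (5S,6R)-5-[(tert-butyldimethylsilyl)oxy]-6-hydroxycyclohexa-1,3-diene-1-carboxylate F1. Its 1,2-reduction with DIBAL-H (CH2Cl2, −78 °C) would give the allylic alcohol, and the fallback rejoins the route at 4.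

Step 8 (Mitsunobu inversion at C3). The activated allylic oxygen may be displaced with allylic transposition, delivering benzoate to C5, or may eliminate. The vinyl oxirane may also be opened by the free carboxylic acid. The fallback separates activation from displacement, keeps the medium non-acidic, and sets out from 9. Sulfonylation with chloromethanesulfonyl chloride (pyridine, CH2Cl2, −20 °C) should give [(1S,2S,3S,6S)-2-acetoxy-3-[(chloromethanesulfonyl)oxy]-7-oxabicyclo[4.1.0]hept-4-en-1-yl]methyl benzoate F2. Treatment with caesium benzoate (from 10 and Cs2CO3) and 18-crown-6 in toluene at rt to 40 °C should then displace the sulfonate with SN2 inversion, and the fallback rejoins the route at 11.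

Step 6 (phosphine contraction of the peroxide). Phosphorus may be delivered to the peroxide oxygen on the quaternary C1 side, which would place the oxirane at C4–C5. Moisture may intercept the phosphorus(V) intermediate to give the ene-1,4-diol, or an ester may transfer to the transient C1 alkoxide. The fallback forms the oxirane without a peroxide and sets out from 6. Direct epoxidation with dimethyldioxirane (acetone/CH2Cl2, −20 °C) is expected to take the trisubstituted C1=C6 alkene, the more nucleophilic of the two, from the α face anti to both β oxygens. The site selectivity between the two alkenes would have to be confirmed. It rejoins the route at 8, bypasses 7, and makes no compound outside the list (F0); the same detour would serve if the photooxygenation of step 5 underperformed.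

**Further compounds**

F1 | step 2 | methyl (5S,6R)-5-[(tert-butyldimethylsilyl)oxy]-6-hydroxycyclohexa-1,3-diene-1-carboxylate | O[C@H]1[C@@H](O[Si](C)(C)C(C)(C)C)C=CC=C1C(=O)OC
F0 | step 6 | none | none
F2 | step 8 | [(1S,2S,3S,6S)-2-acetoxy-3-[(chloromethanesulfonyl)oxy]-7-oxabicyclo[4.1.0]hept-4-en-1-yl]methyl benzoate | CC(=O)O[C@H]1[C@@H](OS(=O)(=O)CCl)C=C[C@@H]2O[C@@]21COC(=O)c1ccccc1
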